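**Retrosynthetic overview**
- Key disconnection: the N2–C3 bond of the pyridine ring, opened together with C4–C4a. This takes 7-bromo-1,3-dimethylisoquinolin-8-yl acetate back to the O-acetyl oxime of 3-bromo-2-hydroxyacetophenone plus propyne. The N–O bond serves as the internal oxidant for the C–N closure.
- The C7–C8' biaryl bond is a routine Suzuki union of that bromide with 5-bromo-1,8-dimethoxy-3-methylnaphthalene, which is borylated in the same flask.
- The naphthalene comes from an aryne/dienolate benzannulation of 2,4-dibromoanisole with N,N-diethyl-3-methylbut-2-enamide, followed by O-methylation.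
- Ring order: in fragment 1 the methyl-bearing ring is annulated onto the anisole ring. In fragment 2 the pyridine ring is annulated onto the phenol ring. The two bicycles are then joined and the acetate is cleaved.

**Assumption:** the SMILES has no stereodescriptor and the molecule has no stereocentre. Its 7,8'-axis is flanked only by OH and a peri C–H and rotates freely at room temperature. The single constitution given is therefore the target and no enantiocontrol is needed.

**Step 1**
Reactants: 1 3-methylbut-2-enoyl chloride; 2 diethylamine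
Product: 3 N,N-diethyl-3-methylbut-2-enamide
Conditions: Et2NH (1.1 equiv), 2 M aq NaOH, CH2Cl2, 0 °C to rt
Reagents that add atoms: none
Why: Schotten–Baumann acylation of a secondary amine by an acid chloride; any deconjugated isomer is harmless because both isomers give the same dienolate in step 2.

**Step 2**
Reactants: 3 N,N-diethyl-3-methylbut-2-enamide; 4 2,4-dibromoanisole
Product: 7 5-bromo-8-methoxy-3-methylnaphthalen-1-ol, via lithium dienolate 5 (not isolated), via 3-bromo-6-methoxybenzyne 6 (not isolated)
Conditions: LDA (3.2 equiv), THF, −78 °C to 0 °C; then 1 M HCl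
Reagents that add atoms: none
Why: LDA removes the most acidic ring proton of 4 (C3–H between the two bromines) and LiBr loss next to the methoxy group gives aryne 6, whose methoxy-induced polarisation sends the γ-carbon of dienolate 5 to the aryne carbon remote from OMe, so that the aryl anion formed ortho to OMe closes on the amide carbonyl, expels diethylamide and tautomerises to the naphthol (aryne–dienolate anionic [4+2] benzannulation), with the second bromine kept para to OMe.

**Step 3**
Reactants: 7 5-bromo-8-methoxy-3-methylnaphthalen-1-ol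
Product: 8 5-bromo-1,8-dimethoxy-3-methylnaphthalene
Conditions: MeI, K2CO3, DMF, 40 °C
Reagents that add atoms: iodomethane CI
Why: Williamson-type O-methylation (SN2 on MeI) of the only acidic OH; the aryl bromide and the ether are inert.

**Step 4**
Reactants: 9 1-(3-bromo-2-hydroxyphenyl)ethan-1-one
Product: 11 2-bromo-6-[(1E)-1-(acetoxyimino)ethyl]phenyl acetate, via (E)-oxime 10 (not isolated)
Conditions: NH2OH (50 wt% in H2O), EtOH, 60 °C; evaporate; then Ac2O (4 equiv), pyridine, DMAP (5 mol%), CH2Cl2, 0 °C to rt
Reagents that add atoms: hydroxylamine NO; acetic anhydride CC(=O)OC(C)=O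
Why: Oxime condensation gives the (E)-isomer (OH anti to the aryl group, favoured sterically and by the phenol O–H···N hydrogen bond), and exhaustive DMAP-catalysed O-acylation at room temperature masks oxime and phenol together faster than the mono-acetate can close to a benzisoxazole.

**Step 5**
Reactants: 11 2-bromo-6-[(1E)-1-(acetoxyimino)ethyl]phenyl acetate; 12 propyne
Product: 13 7-bromo-1,3-dimethylisoquinolin-8-yl acetate
Conditions: Cp*Co(CO)I2 (10 mol%), AgSbF6 (20 mol%), KOAc (20 mol%), pre-stirred 10 min; propyne (4 equiv, condensed in), ClCH2CH2Cl, sealed pressure tube, 110 °C, 16 h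
Reagents that add atoms: none
Why: Proposed new method: a cationic Cp*-cobalt acetate (trivalent cobalt) binds the lone pair of the (E)-oxime nitrogen, which points at the only free ortho C–H, and cleaves that bond by acetate-assisted concerted metalation–deprotonation; propyne then inserts into the Co–aryl bond with its CH terminus on the arene and the methyl-bearing carbon on cobalt (steric and polarity control, as seen for higher 1-alkynes); the alkenyl carbon then bonds to nitrogen while the N–OAc bond breaks, which forms N2–C3, aromatises the pyridine ring, releases AcOH and returns trivalent cobalt without an external oxidant; the aryl acetate stops the phenol from chelating cobalt as a salicyl oxime or closing onto nitrogen; the closest known reaction type is the Cp*-cobalt or Cp*-rhodium oxime-ester/alkyne [4+2] isoquinoline annulation, shown for internal and higher terminal alkynes but, to my knowledge, not for propyne gas on a 2-acyloxy-3-halo ketoxime ester that must build a 1,8-peri-crowded isoquinoline.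

**Step 6**
Reactants: 8 5-bromo-1,8-dimethoxy-3-methylnaphthalene; 13 7-bromo-1,3-dimethylisoquinolin-8-yl acetate
Product: 16 dioncophylleine D, via naphthyl pinacol boronate 14 (not isolated), via biaryl acetate 15 (not isolated)
Conditions: 8 (1.2 equiv), B2pin2 (1.25 equiv), Pd2(dba)3 (2 mol%), XPhos (8 mol%), KOAc, 1,4-dioxane, 100 °C; then 13 (1.0 equiv), 3 M aq K3PO4, 90 °C; then MeOH, 2 M NaOH, rt; work-up at pH 7–8
Reagents that add atoms: bis(pinacolato)diboron CC1(C)OB(OC1(C)C)B1OC(C)(C)C(C)(C)O1 (boron group of 14 only, lost again on coupling)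
Why: Miyaura borylation of the electron-rich bromide, Suzuki–Miyaura coupling under a bulky biaryl phosphine that copes with one ortho substituent plus a peri C–H, and saponification of the aryl acetate run in one flask; the new axis is configurationally labile, so nothing has to be controlled.

**Compound list**
1 | 3-methylbut-2-enoyl chloride | CC(C)=CC(=O)Cl | starting material
2 | diethylamine | CCNCC | starting material
3 | N,N-diethyl-3-methylbut-2-enamide | CC(C)=CC(=O)N(CC)CC | intermediate
4 | 2,4-dibromoanisole | COc1ccc(Br)cc1Br | starting material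
5 | lithium 1-(diethylamino)-3-methylbuta-1,3-dien-1-olate (enolate geometry not defined) | C=C(C)C=C(O[Li])N(CC)CC | intermediate
6 | 3-bromo-6-methoxybenzyne | COC1=CC=C(Br)C#C1 | intermediate
7 | 5-bromo-8-methoxy-3-methylnaphthalen-1-ol | Cc1cc(O)c2c(OC)ccc(Br)c2c1 | intermediate
8 | 5-bromo-1,8-dimethoxy-3-methylnaphthalene | Cc1cc(OC)c2c(OC)ccc(Br)c2c1 | intermediate
9 | 1-(3-bromo-2-hydroxyphenyl)ethan-1-one | CC(=O)c1cccc(Br)c1O | starting material
10 | (1E)-1-(3-bromo-2-hydroxyphenyl)ethan-1-one oxime | C/C(=N\O)c1cccc(Br)c1O | intermediate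
11 | 2-bromo-6-[(1E)-1-(acetoxyimino)ethyl]phenyl acetate | C/C(=N\OC(C)=O)c1cccc(Br)c1OC(C)=O | intermediate
12 | propyne | CC#C | starting material
13 | 7-bromo-1,3-dimethylisoquinolin-8-yl acetate | CC(=O)Oc1c(Br)ccc2cc(C)nc(C)c12 | intermediate
14 | 2-(4,5-dimethoxy-7-methylnaphthalen-1-yl)-4,4,5,5-tetramethyl-1,3,2-dioxaborolane | COc1ccc(B2OC(C)(C)C(C)(C)O2)c2cc(C)cc(OC)c12 | intermediate
15 | 7-(4,5-dimethoxy-7-methylnaphthalen-1-yl)-1,3-dimethylisoquinolin-8-yl acetate | COc1ccc(-c2ccc3cc(C)nc(C)c3c2OC(C)=O)c2cc(C)cc(OC)c12 | intermediate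
16 | dioncophylleine D, 7-(4,5-dimethoxy-7-methylnaphthalen-1-yl)-1,3-dimethylisoquinolin-8-ol | COc1ccc(-c2ccc3cc(C)nc(C)c3c2O)c2cc(C)cc(OC)c12 | target

**Step count**
- Total step count: 6.
- Longest linear sequence: 4 (steps 1, 2, 3, 6). The second branch is steps 4, 5, 6.

**Three steps most likely to fail**

**Step 5, the new annulation.**
- Risks:
  - The planar cobaltacycle presses the oxime methyl against the OAc group, so C–H cobaltation may be slow.
  - Propyne may oligomerise.
  - The oxime ester may drift into Beckmann or benzisoxazole products.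
- Fallback: known chemistry only. It makes the biaryl first and closes the pyridine ring with ammonia. It sets out from 8 and comes back at 16.
  - 2',6'-Dihydroxyacetophenone is brominated with NBS in MeCN at 0 °C to 1-(3-bromo-2,6-dihydroxyphenyl)ethan-1-one F1.
  - Compound 8 is borylated to 14 as in step 6 and coupled with F1 under the same Suzuki–Miyaura conditions to 1-[3-(4,5-dimethoxy-7-methylnaphthalen-1-yl)-2,6-dihydroxyphenyl]ethan-1-one F2.
  - Tf2O (1.05 equiv) and pyridine in CH2Cl2 at −20 °C sulfonylate only the hydroxyl that is not flanked by the naphthyl group. This gives 2-acetyl-4-(4,5-dimethoxy-7-methylnaphthalen-1-yl)-3-hydroxyphenyl trifluoromethanesulfonate F3.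
  - Sonogashira coupling with propyne 12 (Pd(PPh3)2Cl2, CuI, Et3N, DMF, 50 °C) gives 1-[3-(4,5-dimethoxy-7-methylnaphthalen-1-yl)-2-hydroxy-6-(prop-1-yn-1-yl)phenyl]ethan-1-one F4.
  - NH3 in MeOH (7 M, AgOTf 5 mol%, sealed tube, 100 °C) condenses with the ketone, and the imine nitrogen adds 6-endo-dig to the alkyne. This gives 16 directly.

**Step 2, the aryne benzannulation.**
- Risks:
  - LiBr can be lost on either side of the lithiated carbon.
  - Methoxy and bromine compete in steering the dienolate.
  - Diisopropylamine can trap the aryne.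
  - Isomers and a modest yield are therefore possible.
- Fallback: the bromine is introduced after the ring is built. It sets out from 3 and comes back at 7.
  - Dienolate 5 from 3 is combined with 2-bromoanisole and LDA. This generates 3-methoxybenzyne F5, an aryne with a single directing group, and leads to 8-methoxy-3-methylnaphthalen-1-ol F6.
  - Ac2O and pyridine give 8-methoxy-3-methylnaphthalen-1-yl acetate F7, in which the acylated ring is deactivated.
  - NBS in MeCN at 0 °C then brominates para to the methoxy group to 5-bromo-8-methoxy-3-methylnaphthalen-1-yl acetate F8.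
  - Catalytic K2CO3 in MeOH removes the acetate and delivers 7.

**Step 6, the one-flask borylation, coupling and deacetylation.**
- Risks:
  - The electron-rich naphthyl boronate may protodeborylate in hot aqueous base.
  - Early acetate loss would leave an electron-rich bromophenoxide.
  - Homocoupling may occur.
- Fallback: a base-free zinc route in place of boron. It sets out from 8 and comes back at 15.
  - Bromine–lithium exchange (n-BuLi, THF, −78 °C) gives (4,5-dimethoxy-7-methylnaphthalen-1-yl)lithium F9.
  - ZnCl2 converts it into (4,5-dimethoxy-7-methylnaphthalen-1-yl)zinc chloride F10.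
  - Negishi coupling with 13 (Pd2(dba)3, SPhos, THF, 60 °C) gives 15, which is isolated.
  - Catalytic K2CO3 in MeOH then cleaves 15 to 16.

**Further compounds**
F1 | step 5 | 1-(3-bromo-2,6-dihydroxyphenyl)ethan-1-one | CC(=O)c1c(O)ccc(Br)c1O
F2 | step 5 | 1-[3-(4,5-dimethoxy-7-methylnaphthalen-1-yl)-2,6-dihydroxyphenyl]ethan-1-one | COc1ccc(-c2ccc(O)c(C(C)=O)c2O)c2cc(C)cc(OC)c12
F3 | step 5 | 2-acetyl-4-(4,5-dimethoxy-7-methylnaphthalen-1-yl)-3-hydroxyphenyl trifluoromethanesulfonate | COc1ccc(-c2ccc(OS(=O)(=O)C(F)(F)F)c(C(C)=O)c2O)c2cc(C)cc(OC)c12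
F4 | step 5 | 1-[3-(4,5-dimethoxy-7-methylnaphthalen-1-yl)-2-hydroxy-6-(prop-1-yn-1-yl)phenyl]ethan-1-one | COc1ccc(-c2ccc(C#CC)c(C(C)=O)c2O)c2cc(C)cc(OC)c12
F5 | step 2 | 3-methoxybenzyne | COC1=CC=CC#C1
F6 | step 2 | 8-methoxy-3-methylnaphthalen-1-ol | Cc1cc(O)c2c(OC)cccc2c1
F7 | step 2 | 8-methoxy-3-methylnaphthalen-1-yl acetate | Cc1cc(OC(C)=O)c2c(OC)cccc2c1
F8 | step 2 | 5-bromo-8-methoxy-3-methylnaphthalen-1-yl acetate | Cc1cc(OC(C)=O)c2c(OC)ccc(Br)c2c1
F9 | step 6 | (4,5-dimethoxy-7-methylnaphthalen-1-yl)lithium | [Li]c1ccc(OC)c2c(OC)cc(C)cc12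
F10 | step 6 | (4,5-dimethoxy-7-methylnaphthalen-1-yl)zinc chloride | Cl[Zn]c1ccc(OC)c2c(OC)cc(C)cc12
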